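**Retrosynthetic overview**

1. Ring numbering used here: C1 (C=O next to the chain-bearing carbon), C2 (C–OH), C3 (C–CH3), C4 (C=O), C5 (C–H), C6 (C–nonadecyl). The quinone is taken back to the 1-O-methyl ether of its benzene-1,2,4-triol form; oxidative demethylation is the last step.
2. Enabling feature: C3 lies between two oxygen-bearing ring carbons (C2 and C4), so the six-membered ring is a masked cyclic 1,3-dicarbonyl and C2–C3 is a Claisen bond (ester carbon C2 plus α-carbon C3 of an ethyl ketone). The third oxygen, on C1, sits on the α-carbon of that ester and can be carried in by a 2-methoxymalonate.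
3. The only ring (the six-membered carbocycle) is made in one operation from two acyclic pieces, tetracos-4-yn-3-one and dimethyl 2-methoxymalonate. Michael addition joins C1 to C6, Claisen condensation closes the ring at C2–C3, and the spare ester leaves as dimethyl carbonate on aromatisation. This is the Claisen-type folding of a poly-β-carbonyl chain by which polyketide synthases make phenols.
4. The alkynone is assembled from 1-bromononadecane, lithium acetylide and a propanoyl Weinreb amide.

Key step: step 3

Remark: the target has no stereocentre and is treated as its 2-hydroxy-1,4-benzoquinone tautomer; the four starting materials are taken as purchasable.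

**Route**

Step 1
Reactants: 1 1-bromononadecane; 2 lithium acetylide–ethylenediamine complex (LiC≡CH·H2NCH2CH2NH2)
Product: 3 henicos-1-yne
Conditions: 2 (1.5 equiv), DMSO/THF, 0 °C to rt; aq. NH4Cl
Reagents that add atoms: none
Why: SN2 alkylation of monolithium acetylide by an unhindered primary bromide in a dipolar aprotic medium, a standard terminal-alkyne synthesis in which substitution should outrun E2 elimination.

Step 2
Reactants: 3 henicos-1-yne; 4 N-methoxy-N-methylpropanamide
Product: 7 tetracos-4-yn-3-one, via lithium henicos-1-yn-1-ide 5 (not isolated), via lithium hemiaminal alkoxide 6 (not isolated)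
Conditions: n-BuLi (1.05 equiv), THF, 0 °C; then 4, 0 °C to rt; aq. NH4Cl
Reagents that add atoms: none
Why: Weinreb ketone synthesis, in which the lithium acetylide adds once to the N-methoxy-N-methylamide and the chelated adduct 6 releases the alkynone only on aqueous work-up, so no tertiary alcohol should form.

Step 3
Reactants: 7 tetracos-4-yn-3-one; 8 dimethyl 2-methoxymalonate
Product: 11 4-methoxy-2-methyl-5-nonadecylbenzene-1,3-diol, via Michael adduct 9 (not isolated), via cyclohexenedione ester 10 (not isolated)
Conditions: 8 (1.2 equiv), NaOMe (cat.), THF/MeOH, 0 °C to rt; then NaOMe (3 equiv), MeOH, reflux, Ar; aq. HCl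
Reagents that add atoms: none
Why: Proposed new method: the sodium enolate of 8 should add to the β-carbon of alkynone 7 (Michael addition, joining the methoxylated carbon to the chain-bearing carbon) to give 9, the α'-enolate of the ethyl ketone then attacks one ester carbonyl in a 6-(enolendo)-exo-trig Claisen (Dieckmann-type) condensation that closes the only ring by joining the methyl-bearing carbon to the future hydroxyl-bearing carbon, and methoxide finally cleaves the remaining, now non-enolisable β-keto ester of 10 (retro-Claisen) so that dimethyl carbonate leaves and the ring aromatises. The closest known reaction type is the Michael–Dieckmann condensation of malonates with alk-3-en-2-ones that gives dihydroresorcylates, together with the alkoxide dealkoxycarbonylation of non-enolisable β-keto esters; new here are the alkynone oxidation level, which makes a later dehydrogenation unnecessary, and the 2-methoxy group, which brings in the third ring oxygen. No stereocentre survives, because the two sp3 ring carbons of 10 are formed without control and both are flattened on aromatisation. The step needs C-acylation over O-acylation and a cis arrangement of ketone and malonate on the new alkene: anti addition to the alkyne gives the cis isomer directly and methoxide addition–elimination equilibrates the rest, while the enol lactone from O-acylation is reopened by methoxide and cannot tautomerise to a stable 2-pyranone because the malonate carbon is quaternary, so only the carbocyclic path ends in an irreversible event (phenoxide formation). Regiochemistry is fixed by the substrate, since the ethyl CH2 is the only enolisable position that can reach an ester carbonyl through a six-membered transition state.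

Step 4
Reactants: 11 4-methoxy-2-methyl-5-nonadecylbenzene-1,3-diol
Product: 12 Capiquinone C (2-hydroxy-3-methyl-6-nonadecyl-1,4-benzoquinone)
Conditions: (NH4)2Ce(NO3)6 (2.2 equiv), MeCN/CH2Cl2/H2O, 0 °C
Reagents that add atoms: water, O
Why: Oxidative demethylation of a 4-methoxyphenol by two one-electron transfers to tetravalent cerium, in which water captures the aryloxonium ion at the methoxy-bearing carbon and the hemiketal loses methanol to give the 1,4-quinone, while the hydroxyl group next to the former methoxy carbon stays as the enolic OH (the alternative ortho-quinone is only a tautomer of the same product).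

**Compound list**

1 | 1-bromononadecane | CCCCCCCCCCCCCCCCCCCBr | starting material
2 | lithium acetylide–ethylenediamine complex | [Li+].[C-]#C.NCCN | starting material
3 | henicos-1-yne | C#CCCCCCCCCCCCCCCCCCCC | intermediate
4 | N-methoxy-N-methylpropanamide | CCC(=O)N(C)OC | starting material
5 | lithium henicos-1-yn-1-ide | [Li+].[C-]#CCCCCCCCCCCCCCCCCCCC | intermediate (not isolated)
6 | lithium 3-[methoxy(methyl)amino]tetracos-4-yn-3-olate (racemic) | [Li+].CCC([O-])(N(C)OC)C#CCCCCCCCCCCCCCCCCCCC | intermediate (not isolated)
7 | tetracos-4-yn-3-one | CCC(=O)C#CCCCCCCCCCCCCCCCCCCC | intermediate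
8 | dimethyl 2-methoxymalonate (dimethyl 2-methoxypropanedioate) | COC(C(=O)OC)C(=O)OC | starting material
9 | dimethyl 2-methoxy-2-[(4Z)-3-oxotetracos-4-en-5-yl]propanedioate (reacting alkene isomer) | CCC(=O)/C=C(/CCCCCCCCCCCCCCCCCCC)C(OC)(C(=O)OC)C(=O)OC | intermediate (not isolated)
10 | methyl 1-methoxy-5-methyl-2-nonadecyl-4,6-dioxocyclohex-2-ene-1-carboxylate (mixture of diastereomers) | COC(=O)C1(OC)C(=O)C(C)C(=O)C=C1CCCCCCCCCCCCCCCCCCC | intermediate (not isolated)
11 | 4-methoxy-2-methyl-5-nonadecylbenzene-1,3-diol | COc1c(O)c(C)c(O)cc1CCCCCCCCCCCCCCCCCCC | intermediate
12 | Capiquinone C (2-hydroxy-3-methyl-6-nonadecyl-1,4-benzoquinone) | CCCCCCCCCCCCCCCCCCCC1=CC(=O)C(C)=C(O)C1=O | target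

**Step count and risks**

Total step count: 4. Longest linear sequence: 4 steps (1 → 3 → 7 → 11 → 12).

Most likely to fail, first (step 3, the proposed new method). The Michael adduct may be diverted by O-acylation, or by early loss of one ester followed by lactonisation, into a pyranone manifold that does not undergo the ring transformation. Base-induced isomerisation of the alkynone may also outrun conjugate addition. The fallback uses only known chemistry: alkene instead of alkyne oxidation level, unsubstituted malonate, and the C1 oxygen introduced last. It sets out from 7. Lindlar semihydrogenation (H2, Pd/CaCO3 poisoned with Pb(OAc)2, quinoline, EtOAc) should give (4Z)-tetracos-4-en-3-one F1. Michael addition of dimethyl malonate (NaOMe, MeOH, rt) should give dimethyl 2-(3-oxotetracosan-5-yl)propanedioate F2. On heating in the same pot, F2 should undergo the Dieckmann-type closure, again between the methyl-bearing carbon and an ester carbon, to methyl 3-methyl-2,4-dioxo-6-nonadecylcyclohexane-1-carboxylate F3. Aqueous NaOH at reflux followed by HCl and heating should hydrolyse and decarboxylate F3 to 2-methyl-5-nonadecylcyclohexane-1,3-dione F4. Catalytic dehydrogenation (Pd/C, mesitylene, reflux) should give 2-methyl-5-nonadecylbenzene-1,3-diol F5. Teuber oxidation of F5 with (KSO3)2NO in phosphate-buffered aqueous acetone should attack one of the two equivalent ring CH positions para to a hydroxyl and rejoin the route at 12.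

Second (step 4). Over-oxidation, oxidative coupling at the free ring position, or nitration of the electron-rich ring may compete with clean quinone formation. The fallback separates ether cleavage from oxidation and sets out from 11. BBr3 (CH2Cl2, −78 to 0 °C) should cleave the aryl methyl ether to 3-methyl-6-nonadecylbenzene-1,2,4-triol F6. F6 should autoxidise (air, aq. NaHCO3/THF, rt) and rejoin the route at 12.

Third (step 1). E2 elimination of the bromide, or sluggish substitution caused by poor solubility of the C19 bromide in DMSO, may limit alkyne formation. The fallback builds the carbon skeleton with a different nucleophile and sets out from 1. Pent-1-yn-3-ol is doubly deprotonated (n-BuLi, 2 equiv, THF/DMPU, −20 °C) to dilithium pent-1-yn-1-id-3-olate F7. F7 should be C-alkylated by 1 to racemic tetracos-4-yn-3-ol F8. Oxidation of this propargylic alcohol (MnO2, CH2Cl2, rt) should rejoin the route at 7, bypassing 3 to 6.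

**Further compounds**

F1 | step 3 | (4Z)-tetracos-4-en-3-one | CCC(=O)/C=C\CCCCCCCCCCCCCCCCCCC
F2 | step 3 | dimethyl 2-(3-oxotetracosan-5-yl)propanedioate (racemic) | CCC(=O)CC(CCCCCCCCCCCCCCCCCCC)C(C(=O)OC)C(=O)OC
F3 | step 3 | methyl 3-methyl-2,4-dioxo-6-nonadecylcyclohexane-1-carboxylate (mixture of stereoisomers) | COC(=O)C1C(=O)C(C)C(=O)CC1CCCCCCCCCCCCCCCCCCC
F4 | step 3 | 2-methyl-5-nonadecylcyclohexane-1,3-dione (mixture of stereoisomers) | CC1C(=O)CC(CCCCCCCCCCCCCCCCCCC)CC1=O
F5 | step 3 | 2-methyl-5-nonadecylbenzene-1,3-diol | Cc1c(O)cc(CCCCCCCCCCCCCCCCCCC)cc1O
F6 | step 4 | 3-methyl-6-nonadecylbenzene-1,2,4-triol | Cc1c(O)cc(CCCCCCCCCCCCCCCCCCC)c(O)c1O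
F7 | step 1 | dilithium pent-1-yn-1-id-3-olate (racemic) | [Li+].[Li+].CCC([O-])C#[C-]
F8 | step 1 | tetracos-4-yn-3-ol (racemic) | CCC(O)C#CCCCCCCCCCCCCCCCCCCC
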